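The runs stem from a simulated flask for substances that don't exist.

Tuesday's run, in its last row, carries what I need for your flask. It had 7 mM of precatalyst; yours has 5.0 mM, with the same 0.40 mM of racemization catalyst.

in all of them: left-handed substrate 0.10 M; right-handed substrate 0.10 M; racemization catalyst 0.40 mM

|  | coupling partner | precatalyst | remark | time |
|---|---|---|---|---|
| Tuesday's | 0.40 M | 7 mM | run made earlier |  |
| Monday's | 0.40 M | 11 mM | run made earlier |  |
| flask | 0.400 M | 5.0 mM |  | 10 h |

| run | time / h | left-handed substrate / % | right-handed substrate / % | left-handed product / % |
|---|---|---|---|---|
| Tuesday's | 0.500 | 25.5 | 42.5 | 24.9 |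
| Tuesday's | 0.833 | 16.9 | 37.4 | 40.0 |
| Tuesday's | 1.50 | 5.3 | 24.7 | 54.1 |
| Tuesday's | 3.00 | 3.2 | 11.6 | 66.1 |
| Tuesday's | 6.00 | 1.6 | 5.2 | 71.7 |
| Monday's | 0.500 | 20.4 | 40.7 | 34.9 |
| Monday's | 0.833 | 10.6 | 31.2 | 48.3 |
| Monday's | 1.50 | 3.3 | 18.9 | 57.6 |
| Monday's | 3.00 | 0.4 | 8.3 | 66.1 |
| Monday's | 6.00 | 0.1 | 1.0 | 70.5 |

(each reading ± 1 percentage point)

- free catalyst is single-handed; left-handed substrate and right-handed substrate are mirror images of each other, charged as a racemate, each of them at the stated concentration
- steps under discussion: left-handed substrate + racemization catalyst <-> right-handed substrate + racemization catalyst; coupling partner + racemization catalyst -> spent catalyst; coupling partner + free catalyst + left-handed substrate -> free catalyst + left-handed product; coupling partner + free catalyst + right-handed substrate -> free catalyst + right-handed product; precatalyst <-> free catalyst; coupling partner <-> dormant form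
- an excess is below zero if the other one leads

- part of the left-handed substrate and right-handed substrate charged together that has reacted at 10 h
- excess of left-handed product over right-handed product in the product at 10 h
- excess of right-handed substrate over left-handed substrate among what is left of the two at 10 h

Your quick forecast says 94.5% reacted, a product excess of 48% and a substrate excess of 53%, between 38% and 70%, with racemization fading “as the racemization catalyst is killed by the partner”. I reckon the third myself.

Let coupling remove left-handed and right-handed substrate with pseudo-first-order constants kL and kR, and let racemization run at kr each way. With these constants held, their ratio stops moving where c(right-handed substrate)/c(left-handed substrate) minus its inverse equals (kL − kR)/kr. Tuesday's readings at 6.00 h give 2.94 for that difference. It is rough, since the left-handed reading is 1.6% with a scatter of 1 percentage point. This is what I carry: the lean, the selectivity gap over racemization.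

The excess is (√(4 + lean^2) − 2)/lean, near zero for a small lean and near full for a large one. That joins the two ends. I assume the gap scales with the precatalyst charge, so your flask has a lean of 2.10 and an excess of 42.9%, lower than your number. That holds racemization at its level of 6.00 h on Tuesday, and your flask runs to 10 h, so I commit to it as a low estimate.

    left-handed substrate + racemization catalyst ⇌ right-handed substrate + racemization catalyst, rate k1*[racemization catalyst]*[left-handed substrate] forward; the back reaction follows from the equilibrium constant (k = 38.8 /M/min)
    coupling partner + racemization catalyst → spent catalyst (k = 0.0414 /M/min)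
    coupling partner + free catalyst + left-handed substrate → free catalyst + left-handed product (k = 115 /M²/min)
    coupling partner + free catalyst + right-handed substrate → free catalyst + right-handed product (k = 16.2 /M²/min)
    precatalyst ⇌ free catalyst (K = 0.404, k = 0.00738 /min)
    coupling partner ⇌ dormant form (K = 2.53, k = 0.00571 /min)

The flask gives 94.5% reacted, a product excess of 52.4% and a substrate excess of 67.7%, with a lean of 5.01 at 10.0 h, above my 2.10. In your flask the half-life of left-handed substrate by forward racemization alone grows from 1.3 h at 0.729 h to 9.2 h at 10.0 h, and by then coupling uses left-handed substrate 7.4 times as fast as that forward step. The neighbour flask with 6.8 × 10⁻⁴ M of racemization catalyst, 1.70 times the charge, ends with a lean of 2.85 and a substrate excess of 52.0%.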